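The ester is cut at its carbonyl carbon: C1′ comes from carbon monoxide, so the O3–C1′ and C1′–C2′ bonds are made together in one palladium-catalysed alkoxycarbonylation that joins the ring A carbinol (C3–OH, next to the C4 methyl), CO and an (E,E)-dienyl iodide. The step exploits that O3 on ring A is the only free hydroxyl and that C1′ sits between O3 and the C2′=C3′–C4′=C5′ diene. The precursors are the trinor-eremophilane trienone with the ring B C7 enol masked as a TBS ether (from (S)-carvone, 3β-hydroxyl set by hydride reduction) and the silyl-protected (R)-dienyl iodide. Fluoride then frees both hydroxyls.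

Key step: step 16

Remark on numbering: eremophilane numbering is used for the core (ring A = C1, C2, C3, C4, C5, C10; ring B = C5 to C10; methyls on C4 and C5; β = the face of the C5 methyl), primed numbers for the acyl chain (C1′ = ester carbonyl, C6′ = stereocentre).

**Core alcohol (steps 1–10)**

Step 1
Reactants: 1 (S)-carvone; 2 methylmagnesium bromide
Product: 4 trimethyl{[(3S,5S)-2,3-dimethyl-5-(prop-1-en-2-yl)cyclohex-1-en-1-yl]oxy}silane, via bromomagnesium enolate 3 (not isolated)
Conditions: CuBr·SMe2 (10 mol%), Me3SiCl, DMPU, THF, −78 to −40 °C; Et3N quench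
Reagents that add atoms: chlorotrimethylsilane, C[Si](C)(C)Cl
Why: Copper-catalysed conjugate addition of the Grignard reagent with in situ O-silylation should deliver the methyl group axially and anti to the isopropenyl group, which fixes the future C4 centre (3S in 4) and stores the regiodefined enolate as its silyl ether.

Step 2
Reactants: 4 silyl enol ether; 5 3-(trimethylsilyl)but-3-en-2-one
Product: 8 (4aR,5S,7S)-4a,5-dimethyl-7-(prop-1-en-2-yl)-4,4a,5,6,7,8-hexahydronaphthalen-2(3H)-one, via lithium enolate 6 (not isolated), via silyl diketone 7 (not isolated)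
Conditions: MeLi, THF, 0 °C; 5, −78 → 0 °C; then KOH, MeOH, reflux
Reagents that add atoms: none
Why: Stork–Ganem variant of the Robinson annulation: the lithium enolate adds to the α-silyl enone on the face opposite the adjacent pseudoaxial methyl, so the quaternary C5 centre forms with the two methyls cis, and KOH/MeOH then cleaves the C–Si bond and drives the aldol condensation.

Step 3
Reactants: 8 isopropenyl octalone
Product: 10 (4aR,5S)-4a,5-dimethyl-4,4a,5,6-tetrahydronaphthalen-2(3H)-one, via methoxy hydroperoxide 9 (not isolated)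
Conditions: O3, CH2Cl2/MeOH, −78 °C (indicator end point); then Cu(OAc)2·H2O, FeSO4·7H2O, −78 °C → rt
Reagents that add atoms: none
Why: Dealkenylative fragmentation of the Schreiber type: ozone attacks only the electron-rich isopropenyl alkene, FeSO4 cleaves the O–O bond, β-scission expels methyl acetate and Cu(OAc)2 oxidises the C2 radical to the alkene, which should form towards C1 because those hydrogens are vinylogously activated and the product is the conjugated dienone.

Step 4
Reactants: 10 linear dienone
Product: 11 8,8-(ethylenedioxy)-4β,5β-dimethyl-11,12,13-trinoreremophila-1(10),2-diene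
Conditions: HOCH2CH2OH, p-TsOH·H2O (cat.), benzene, reflux, Dean–Stark
Reagents that add atoms: ethylene glycol, OCCO
Why: Acid-catalysed ketalisation of a linear dienone is known from steroidal 4,6-dien-3-ones to move both double bonds out of conjugation, which here masks C8 and places a cisoid C10=C1–C2=C3 diene in ring A.

Step 5
Reactants: 11 diene ketal
Product: 13 8,8-(ethylenedioxy)-10α-hydroxy-4β,5β-dimethyl-11,12,13-trinoreremophil-1-en-3-one, via endoperoxide 12 (not isolated)
Conditions: O2, tetraphenylporphyrin (cat.), visible light, CH2Cl2, 0 °C; then Et3N, rt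
Reagents that add atoms: oxygen, O=O
Why: Singlet oxygen adds [4+2] across C10 and C3 of the homoannular diene and Et3N then removes the only bridgehead hydrogen (C3–H) in a Kornblum–DeLaMare rearrangement to give the C3 ketone; the facial sense of the cycloaddition does not matter because C3 is now sp2 and C10 becomes sp2 in step 6.

Step 6
Reactants: 13 hydroxy enone ketal
Product: 14 8,8-(ethylenedioxy)-4β,5β-dimethyl-11,12,13-trinoreremophila-1,9-dien-3-one
Conditions: Burgess reagent, benzene, 50 °C
Reagents that add atoms: none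
Why: Burgess dehydration, a syn elimination of the tertiary sulfamate towards the only β-hydrogens (on C9), should give the linear dienone under neutral conditions that leave the ketal and the C4 centre untouched.

Step 7
Reactants: 14 dienone ketal
Product: 16 (4aR,5R,6S)-6-hydroxy-4a,5-dimethyl-4,4a,5,6-tetrahydronaphthalen-2(3H)-one (3β-hydroxy-1,9-dien-8-one), via hydroxy ketal 15 (not isolated)
Conditions: iBu2AlH, CH2Cl2, −78 °C; then 1 M HCl, THF, 0 °C
Reagents that add atoms: water, O
Why: 1,2-Reduction by the bulky aluminium hydride should occur from the α face, opposite the pseudoaxial C5 methyl that is 1,3 to the carbonyl carbon (steric approach control, as in hydride reductions of angular-methyl decalones), which sets the 3β (3S) carbinol cis to both methyls; dilute acid then hydrolyses the dienyl ketal to the C8 ketone, already conjugated with both double bonds.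

Step 8
Reactants: 16 hydroxy dienone
Product: 18 3β,7α-dihydroxy-4β,5β-dimethyl-11,12,13-trinoreremophila-1,9-dien-8-one (7α epimer expected as the major one), via disodium dianion 17 (not isolated)
Conditions: NaN(SiMe3)2 (2.2 equiv), THF, −78 °C; 2-(phenylsulfonyl)-3-phenyloxaziridine; aq. NH4Cl
Reagents that add atoms: 2-(phenylsulfonyl)-3-phenyloxaziridine, O=S(=O)(N1OC1c1ccccc1)c1ccccc1
Why: Enolate hydroxylation with a Davis oxaziridine: the first equivalent of base forms the C3 alkoxide, the second deprotonates kinetically at the α′ methylene C7, and oxygen transfer should occur mainly from the α face, although the C7 configuration is erased in step 9.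

Step 9
Reactants: 18 α′-hydroxy ketone
Product: 20 3β,7-dihydroxy-4β,5β-dimethyl-11,12,13-trinoreremophila-1,6,9-trien-8-one, via 7,8-dione 19 (not isolated)
Conditions: Cu(OAc)2·H2O (2.2 equiv), MeOH, rt, argon
Reagents that add atoms: none
Why: Cu(OAc)2 oxidises α-ketols through the enediol to 1,2-diones without touching the isolated allylic C3 alcohol, and the dione tautomerises towards C6 to the hydrogen-bonded diosphenol.

Step 10
Reactants: 20 diosphenol
Product: 21 (4aS,5R,6S)-3-[(tert-butyldimethylsilyl)oxy]-6-hydroxy-4a,5-dimethyl-5,6-dihydronaphthalen-2(4aH)-one (core alcohol)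
Conditions: TBSCl (1.1 equiv), imidazole, DMF, 0 °C
Reagents that add atoms: tert-butyldimethylsilyl chloride, CC(C)(C)[Si](C)(C)Cl
Why: Silylation should be selective for the acidic, unhindered enol hydroxyl over the axial C3 hydroxyl, which is shielded by the C4 and C5 methyls, so the core carries one protecting group and one free hydroxyl.

**Dienyl iodide (steps 11–15)**

Step 11
Reactants: 22 butanal; 23 formaldehyde (37% aqueous); 24 ethyl (triphenylphosphoranylidene)acetate
Product: 26 ethyl (R,E)-4-(hydroxymethyl)hex-2-enoate, via hydroxy aldehyde 25 (not isolated)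
Conditions: (R)-2-[diphenyl(trimethylsilyloxy)methyl]pyrrolidine (20 mol%), pH 7 buffer (KH2PO4/K2HPO4), toluene, rt; then 24, rt
Reagents that add atoms: none
Why: Enamine-catalysed α-hydroxymethylation: formaldehyde should approach the E-enamine on the face away from the bulky diphenyl(silyloxy)methyl group of the (R)-catalyst to give the (S)-aldehyde, which is trapped at once by an E-selective Wittig reaction so that the labile α-centre cannot racemise.

Step 12
Reactants: 26 hydroxy enoate
Product: 27 ethyl (R,E)-4-{[(tert-butyldimethylsilyl)oxy]methyl}hex-2-enoate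
Conditions: TBSCl, imidazole, CH2Cl2, rt
Reagents that add atoms: tert-butyldimethylsilyl chloride, CC(C)(C)[Si](C)(C)Cl
Why: Standard silylation of the primary alcohol gives a group that survives the later steps and leaves together with the enol silyl ether at the end.

Step 13
Reactants: 27 silyl enoate
Product: 28 (R,E)-4-{[(tert-butyldimethylsilyl)oxy]methyl}hex-2-en-1-ol
Conditions: iBu2AlH, CH2Cl2, −78 °C; aq. potassium sodium tartrate
Reagents that add atoms: none
Why: iBu2AlH reduces the α,β-unsaturated ester in a 1,2 sense to the allylic alcohol without affecting the alkene geometry or the stereocentre.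

Step 14
Reactants: 28 allylic alcohol
Product: 29 (R,E)-4-{[(tert-butyldimethylsilyl)oxy]methyl}hex-2-enal
Conditions: MnO2, CH2Cl2, rt
Reagents that add atoms: none
Why: MnO2 oxidises allylic alcohols selectively to enals under neutral conditions, which avoids epimerisation at the γ-stereocentre.

Step 15
Reactants: 29 enal; 30 iodoform
Product: 31 tert-butyl{[(2R,3E,5E)-2-ethyl-6-iodohexa-3,5-dien-1-yl]oxy}dimethylsilane
Conditions: CrCl2, THF/1,4-dioxane, 0 °C → rt, dark
Reagents that add atoms: none
Why: Takai iodo-olefination: the geminal dichromium species made from iodoform and CrCl2 adds to the aldehyde and eliminates to the E-vinyl iodide, here the (1E,3E)-dienyl iodide, under non-basic conditions.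

**Coupling and deprotection (steps 16–17)**

Step 16
Reactants: 21 core alcohol; 31 dienyl iodide; 32 carbon monoxide
Product: 33 bis-silyl ether of the target
Conditions: Pd(OAc)2 (10 mol%), Xantphos (12 mol%), DMAP (20 mol%), iPr2NEt (3 equiv), CO (1 atm), toluene, 60 °C; 31 in 1.5-fold excess
Reagents that add atoms: none
Why: Zerovalent palladium, formed in situ from Pd(OAc)2, phosphine and CO, adds oxidatively to the C–I bond of 31 with retention of the E,E geometry, CO inserts to give a dienoylpalladium iodide (new C1′–C2′ bond), and the C3 hydroxyl of 21, helped by the amine base and by DMAP as acyl-transfer relay, attacks the acyl carbon (new C1′–O bond) while iPr2NEt takes up HI. The closest known reaction type is the palladium-catalysed alkoxycarbonylation of alkenyl iodides with secondary alcohols, as used for carbonylative esterification and macrolactonisation. No ring is closed and no stereocentre is created; the C3–O bond is never broken, so the 3S configuration, the C6′ centre and both alkene geometries pass through unchanged. The step needs chemoselectivity: acylation at O3 only, which the TBS ether on the C7 enol secures by leaving a single free hydroxyl, and carbonylation in preference to direct coupling or ionisation of the allylic ester formed, which the CO-saturated medium, the wide-bite-angle diphosphine and the moderate temperature favour by holding palladium as the divalent acyl complex. The excess of iodide lets the more valuable alcohol be consumed, and the neutral acyl donor avoids a free dienoic acid and harsh activation at the hindered carbinol.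

Step 17
Reactants: 33 bis-silyl ether
Product: 34 septeremophilane E
Conditions: HF·pyridine, pyridine, THF, 0 °C → rt
Reagents that add atoms: none
Why: Fluoride cleaves both Si–O bonds (primary alkyl silyl ether and enol silyl ether) while the pyridine buffer protects the allylic dienoate and the cross-conjugated trienone, so the diosphenol and the primary alcohol should be released without migration or elimination.

**Compound list**

1 | (S)-carvone, (5S)-2-methyl-5-(prop-1-en-2-yl)cyclohex-2-en-1-one | CC1=CC[C@@H](CC1=O)C(C)=C | starting material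
2 | methylmagnesium bromide | C[Mg]Br | starting material
3 | bromomagnesium (3S,5S)-2,3-dimethyl-5-(prop-1-en-2-yl)cyclohex-1-en-1-olate | C1[C@H](C(C)=C)CC(O[Mg]Br)=C(C)[C@H]1C | intermediate
4 | trimethyl{[(3S,5S)-2,3-dimethyl-5-(prop-1-en-2-yl)cyclohex-1-en-1-yl]oxy}silane | C1[C@H](C(C)=C)CC(O[Si](C)(C)C)=C(C)[C@H]1C | intermediate
5 | 3-(trimethylsilyl)but-3-en-2-one | CC(=O)C(=C)[Si](C)(C)C | starting material
6 | lithium (3S,5S)-2,3-dimethyl-5-(prop-1-en-2-yl)cyclohex-1-en-1-olate | C1[C@H](C(C)=C)CC(O[Li])=C(C)[C@H]1C | intermediate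
7 | (2R,3S,5S)-2,3-dimethyl-2-[3-oxo-2-(trimethylsilyl)butyl]-5-(prop-1-en-2-yl)cyclohexan-1-one (silyl-bearing carbon as a mixture) | C1[C@H](C(C)=C)CC(=O)[C@](C)(CC([Si](C)(C)C)C(C)=O)[C@H]1C | intermediate
8 | (4aR,5S,7S)-4a,5-dimethyl-7-(prop-1-en-2-yl)-4,4a,5,6,7,8-hexahydronaphthalen-2(3H)-one | C1[C@H](C(C)=C)CC2=CC(=O)CC[C@]2(C)[C@H]1C | intermediate
9 | (4aR,5S,7S)-7-(1-hydroperoxy-1-methoxyethyl)-4a,5-dimethyl-4,4a,5,6,7,8-hexahydronaphthalen-2(3H)-one (peroxy carbon as a mixture) | C1[C@H](C(C)(OC)OO)CC2=CC(=O)CC[C@]2(C)[C@H]1C | intermediate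
10 | (4aR,5S)-4a,5-dimethyl-4,4a,5,6-tetrahydronaphthalen-2(3H)-one | C1C=CC2=CC(=O)CC[C@]2(C)[C@H]1C | intermediate
11 | 8,8-(ethylenedioxy)-4β,5β-dimethyl-11,12,13-trinoreremophila-1(10),2-diene | C1=CC=C2CC3(OCCO3)CC[C@]2(C)[C@H]1C | intermediate
12 | 3α,10α-epidioxy-8,8-(ethylenedioxy)-4β,5β-dimethyl-11,12,13-trinoreremophil-1-ene | C[C@H]1[C@H]2C=C[C@@]3(OO2)CC4(OCCO4)CC[C@]13C | intermediate
13 | 8,8-(ethylenedioxy)-10α-hydroxy-4β,5β-dimethyl-11,12,13-trinoreremophil-1-en-3-one | C[C@H]1C(=O)C=C[C@@]2(O)CC3(OCCO3)CC[C@]12C | intermediate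
14 | 8,8-(ethylenedioxy)-4β,5β-dimethyl-11,12,13-trinoreremophila-1,9-dien-3-one | C[C@H]1C(=O)C=CC2=CC3(OCCO3)CC[C@]12C | intermediate
15 | 8,8-(ethylenedioxy)-4β,5β-dimethyl-11,12,13-trinoreremophila-1,9-dien-3β-ol | C[C@H]1[C@@H](O)C=CC2=CC3(OCCO3)CC[C@]12C | intermediate
16 | (4aR,5R,6S)-6-hydroxy-4a,5-dimethyl-4,4a,5,6-tetrahydronaphthalen-2(3H)-one | O[C@H]1C=CC2=CC(=O)CC[C@]2(C)[C@H]1C | intermediate
17 | disodium alkoxide-enolate of 16 (C3 alkoxide, C7=C8 enolate) | [Na]O[C@H]1C=CC2=CC(O[Na])=CC[C@]2(C)[C@H]1C | intermediate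
18 | 3β,7α-dihydroxy-4β,5β-dimethyl-11,12,13-trinoreremophila-1,9-dien-8-one | O[C@H]1C=CC2=CC(=O)[C@H](O)C[C@]2(C)[C@H]1C | intermediate
19 | 3β-hydroxy-4β,5β-dimethyl-11,12,13-trinoreremophila-1,9-diene-7,8-dione | O[C@H]1C=CC2=CC(=O)C(=O)C[C@]2(C)[C@H]1C | intermediate
20 | 3β,7-dihydroxy-4β,5β-dimethyl-11,12,13-trinoreremophila-1,6,9-trien-8-one | O[C@H]1C=CC2=CC(=O)C(O)=C[C@]2(C)[C@H]1C | intermediate
21 | (4aS,5R,6S)-3-[(tert-butyldimethylsilyl)oxy]-6-hydroxy-4a,5-dimethyl-5,6-dihydronaphthalen-2(4aH)-one | O[C@H]1C=CC2=CC(=O)C(O[Si](C)(C)C(C)(C)C)=C[C@]2(C)[C@H]1C | intermediate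
22 | butanal | CCCC=O | starting material
23 | formaldehyde | C=O | starting material
24 | ethyl (triphenylphosphoranylidene)acetate | CCOC(=O)C=P(c1ccccc1)(c1ccccc1)c1ccccc1 | starting material
25 | (S)-2-(hydroxymethyl)butanal | CC[C@H](C=O)CO | intermediate
26 | ethyl (R,E)-4-(hydroxymethyl)hex-2-enoate | CC[C@H](/C=C/C(=O)OCC)CO | intermediate
27 | ethyl (R,E)-4-{[(tert-butyldimethylsilyl)oxy]methyl}hex-2-enoate | CC[C@H](/C=C/C(=O)OCC)CO[Si](C)(C)C(C)(C)C | intermediate
28 | (R,E)-4-{[(tert-butyldimethylsilyl)oxy]methyl}hex-2-en-1-ol | CC[C@H](/C=C/CO)CO[Si](C)(C)C(C)(C)C | intermediate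
29 | (R,E)-4-{[(tert-butyldimethylsilyl)oxy]methyl}hex-2-enal | CC[C@H](/C=C/C=O)CO[Si](C)(C)C(C)(C)C | intermediate
30 | iodoform | IC(I)I | starting material
31 | tert-butyl{[(2R,3E,5E)-2-ethyl-6-iodohexa-3,5-dien-1-yl]oxy}dimethylsilane | CC[C@H](/C=C/C=C/I)CO[Si](C)(C)C(C)(C)C | intermediate
32 | carbon monoxide | [C-]#[O+] | starting material
33 | (2E,4E,6R)-6-{[(tert-butyldimethylsilyl)oxy]methyl}octa-2,4-dienoate of 21 (bis-silyl ether of the target) | CC[C@H](/C=C/C=C/C(=O)O[C@H]1C=CC2=CC(=O)C(O[Si](C)(C)C(C)(C)C)=C[C@]2(C)[C@H]1C)CO[Si](C)(C)C(C)(C)C | intermediate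
34 | septeremophilane E, (3S,4R,5S)-3β-[(2E,4E,6R)-6-(hydroxymethyl)octa-2,4-dienoyloxy]-7-hydroxy-11,12,13-trinoreremophila-1,6,9-trien-8-one | CC[C@H](/C=C/C=C/C(=O)O[C@H]1C=CC2=CC(=O)C(O)=C[C@]2(C)[C@H]1C)CO | target

**Totals**

Total step count: 17. Longest linear sequence: 12 steps (steps 1–10, 16 and 17, from (S)-carvone).

**Steps most likely to fail, with fallbacks**

The key coupling, step 16, carries the main risk. Alcoholysis of the dienoylpalladium by the hindered C3 hydroxyl may be slow, so that reduction or homocoupling of the iodide, or palladium-induced ionisation of the allylic ester already formed, takes over. The fallback separates carbonylation from esterification. Setting out from iodide 31, hydroxycarbonylation (Pd(OAc)2, Xantphos, CO, H2O, Et3N, THF) would give (2E,4E,6R)-6-{[(tert-butyldimethylsilyl)oxy]methyl}octa-2,4-dienoic acid F1. 2,4,6-Trichlorobenzoyl chloride and Et3N would turn it into the mixed anhydride F2, which with alcohol 21 and DMAP in toluene would acylate O3 and come back to the route at 33.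

The α′-hydroxylation, step 8, is the second risk. Enolisation of the alkoxide-bearing dienone may be incomplete or unselective, and the unprotected allylic alcohol limits the choice of oxidant in step 9. The fallback masks C3–OH for three steps:
- Setting out from 16, TESCl and imidazole would give the triethylsilyl ether F3.
- NaN(SiMe3)2 would form the sodium enolate F4, and the Davis oxaziridine would give the α′-hydroxy ketone F5.
- Dess–Martin periodinane would oxidise F5 to the 7,8-dione F6, which enolises to the diosphenol F7.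
- TBSCl and imidazole would give the bis-silyl compound F8.
- PPTS in MeOH at 0 °C would remove the more labile alkyl triethylsilyl ether and come back to the route at 21.

The dealkenylation, step 3, is the third risk. The radical fragmentation may give a mixture of alkene regioisomers or a low mass balance. The fallback replaces the radical path by an ionic one. Setting out from 8, ozonolysis in CH2Cl2/MeOH gives hydroperoxide 9 as before. Ac2O, Et3N and DMAP would acylate it to the peracetate F9, which undergoes Criegee rearrangement with retention to the 2α-acetate F10. DBU in toluene at 80 °C would then eliminate acetic acid by a vinylogous E1cB path through the C1 hydrogens and come back to the route at 10.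

**Further compounds**

F1 | step 16 | (2E,4E,6R)-6-{[(tert-butyldimethylsilyl)oxy]methyl}octa-2,4-dienoic acid | CC[C@H](/C=C/C=C/C(=O)O)CO[Si](C)(C)C(C)(C)C
F2 | step 16 | mixed anhydride of F1 with 2,4,6-trichlorobenzoic acid | CC[C@H](/C=C/C=C/C(=O)OC(=O)c1c(Cl)cc(Cl)cc1Cl)CO[Si](C)(C)C(C)(C)C
F3 | step 8 | 3β-(triethylsilyloxy)-4β,5β-dimethyl-11,12,13-trinoreremophila-1,9-dien-8-one | CC[Si](CC)(CC)O[C@H]1C=CC2=CC(=O)CC[C@]2(C)[C@H]1C
F4 | step 8 | sodium C7=C8 enolate of F3 | CC[Si](CC)(CC)O[C@H]1C=CC2=CC(O[Na])=CC[C@]2(C)[C@H]1C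
F5 | step 8 | 7α-hydroxy-3β-(triethylsilyloxy)-4β,5β-dimethyl-11,12,13-trinoreremophila-1,9-dien-8-one | CC[Si](CC)(CC)O[C@H]1C=CC2=CC(=O)[C@H](O)C[C@]2(C)[C@H]1C
F6 | step 8 | 3β-(triethylsilyloxy)-4β,5β-dimethyl-11,12,13-trinoreremophila-1,9-diene-7,8-dione | CC[Si](CC)(CC)O[C@H]1C=CC2=CC(=O)C(=O)C[C@]2(C)[C@H]1C
F7 | step 8 | 7-hydroxy-3β-(triethylsilyloxy)-4β,5β-dimethyl-11,12,13-trinoreremophila-1,6,9-trien-8-one | CC[Si](CC)(CC)O[C@H]1C=CC2=CC(=O)C(O)=C[C@]2(C)[C@H]1C
F8 | step 8 | 7-[(tert-butyldimethylsilyl)oxy]-3β-(triethylsilyloxy)-4β,5β-dimethyl-11,12,13-trinoreremophila-1,6,9-trien-8-one | CC[Si](CC)(CC)O[C@H]1C=CC2=CC(=O)C(O[Si](C)(C)C(C)(C)C)=C[C@]2(C)[C@H]1C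
F9 | step 3 | peracetate of hydroperoxide 9 | C1[C@H](C(C)(OC)OOC(C)=O)CC2=CC(=O)CC[C@]2(C)[C@H]1C
F10 | step 3 | 2α-acetoxy-4β,5β-dimethyl-11,12,13-trinoreremophil-9-en-8-one | C1[C@H](OC(C)=O)CC2=CC(=O)CC[C@]2(C)[C@H]1C
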